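**Retrosynthetic overview**

- Feature: ring B carries two prenyl-derived C5 units, the intact 3-methylbut-2-enyl group on C2' and the unit oxidised into ring D (O4'–C2''Me2–C3''H(OH)–C4''H(OH)–C5'). Only the ring D unit is assembled with a hydroxyl on C4'' next to its C2''=C3'' alkene, so a hydroxyl-directed epoxidation can pick it out and leave the C2' prenyl alkene alone.
- Last disconnections: 3'-O-allyl removal; ring D by O4'–C2'' bond formation, a weak-acid 6-endo opening of the erythro (3''R,4''R) epoxy alcohol by the free 4'-phenol; epoxy alcohol by Ti(OiPr)4/D-(−)-tartrate epoxidation of the C5' allylic alcohol, made from the C5' aldehyde and 2-methylprop-1-enylmagnesium bromide.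
- C5' aldehyde by ortho-formylation of the 4'-phenol; C2' prenyl by O-(1,1-dimethylallyl)ation of 3'-OH and aromatic Claisen shift; the two ring B oxygens are told apart from the outset (acetal on O4', free O3').
- Flavan core: asymmetric conjugate addition of the ring B boronic acid to 7-silyloxychromone sets C2 (S), then the C4 oxygen is removed.
- Order of rings: A and C arrive in the chromone, B is attached in step 5, D is closed in step 18.

Key step: step 18

Assumption: the (R)-configured pyridine–oxazoline ligand is taken to give the 2S adduct in step 5, by transfer of the facial preference that the (S)-ligand shows with cyclic enones; flavan numbering is used, ring B primed, ring D carbons written C2'' (CMe2), C3'' and C4'' (bonded to C5').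

**Route**

Step 1
Reactants: 1 7-hydroxychromone
Product: 2 7-(triisopropylsilyloxy)chromone
Conditions: i-Pr3SiCl, imidazole, DMF, 23 °C
Reagents that add atoms: triisopropylsilyl chloride, CC(C)[Si](Cl)(C(C)C)C(C)C
Why: Silyl ether formation at the only hydroxyl group (the acidic 7-OH) gives a bulky aryl silyl ether that should survive the weakly acidic aqueous coupling, hydride, dilute acid, zerovalent palladium and Grignard steps and is cleaved by fluoride in step 17.

Step 2
Reactants: 3 5-bromo-2-hydroxybenzaldehyde
Product: 4 5-bromo-2-(methoxymethoxy)benzaldehyde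
Conditions: MeOCH2Cl, i-Pr2NEt, CH2Cl2, 0 to 23 °C
Reagents that add atoms: chloromethyl methyl ether, COCCl
Why: Williamson-type O-alkylation of the phenol gives the methoxymethyl acetal that masks the future O4' until step 12 and cannot migrate to the neighbouring oxygen introduced next.

Step 3
Reactants: 4 5-bromo-2-(methoxymethoxy)benzaldehyde
Product: 6 5-bromo-2-(methoxymethoxy)phenol, via aryl formate 5 (not isolated)
Conditions: mCPBA, CH2Cl2, 23 °C; then K2CO3 (cat.), MeOH, 0 °C
Reagents that add atoms: 3-chloroperoxybenzoic acid, OOC(=O)c1cccc(Cl)c1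
Why: Baeyer–Villiger oxidation of the aldehyde (Dakin-type) proceeds with migration of the electron-rich ortho-alkoxyaryl group to give formate 5, and methanolysis of this aryl ester releases the phenol that becomes O3', so that the two catechol oxygens are differentiated from the start.

Step 4
Reactants: 6 5-bromo-2-(methoxymethoxy)phenol
Product: 9 [3-hydroxy-4-(methoxymethoxy)phenyl]boronic acid, via dilithiated phenoxide 7 (not isolated), via lithium aryltriisopropoxyborate 8 (not isolated)
Conditions: n-BuLi (2.2 equiv), THF, −78 °C; B(OiPr)3, −78 to 0 °C; aq. NH4Cl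
Reagents that add atoms: triisopropyl borate, CC(C)OB(OC(C)C)OC(C)C; water, O
Why: The first equivalent of n-BuLi deprotonates the phenol and the second effects bromine–lithium exchange, after which borylation of the aryllithium with B(OiPr)3 and mild hydrolysis (pH near 6, which spares the acetal) should give the boronic acid.

Step 5
Reactants: 2 7-(triisopropylsilyloxy)chromone; 9 [3-hydroxy-4-(methoxymethoxy)phenyl]boronic acid
Product: 10 (2S)-3'-hydroxy-4'-(methoxymethoxy)-7-(triisopropylsilyloxy)flavanone
Conditions: 9 (2 equiv), Pd(OCOCF3)2 (5 mol %), (R)-t-BuPyOx (6 mol %), NH4PF6 (30 mol %), H2O (5 equiv), ClCH2CH2Cl, 60 °C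
Reagents that add atoms: none
Why: Asymmetric conjugate addition of an arylboronic acid to a chromone under cationic divalent palladium–pyridine-oxazoline catalysis: the aryl–palladium species adds across C2=C3 with the tert-butyl group of the ligand leaving one face of C2 open, protonation of the palladium enolate releases the flavanone, and the (R)-ligand [(R)-4-tert-butyl-2-(pyridin-2-yl)-4,5-dihydrooxazole] is chosen to set 2S.

Step 6
Reactants: 10 (2S)-3'-hydroxy-4'-(methoxymethoxy)-7-(triisopropylsilyloxy)flavanone
Product: 11 (2S)-3'-hydroxy-4'-(methoxymethoxy)-7-(triisopropylsilyloxy)flavan-4-ol (C4 epimers)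
Conditions: NaBH4, THF–MeOH, 0 °C
Reagents that add atoms: none
Why: Borohydride reduction of the aryl ketone, expected to favour the 2,4-cis (4S) alcohol by axial hydride delivery, though the C4 configuration is of no consequence because C4 becomes CH2 in step 7.

Step 7
Reactants: 11 (2S)-3'-hydroxy-4'-(methoxymethoxy)-7-(triisopropylsilyloxy)flavan-4-ol (C4 epimers)
Product: 12 (2S)-3'-hydroxy-4'-(methoxymethoxy)-7-(triisopropylsilyloxy)flavan
Conditions: Et3SiH, CF3CO2H (3 equiv), CH2Cl2, −20 °C
Reagents that add atoms: none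
Why: Ionic hydrogenation: the C4 hydroxyl, flanked by the ortho ring oxygen and the para silyloxy group, ionises with a few equivalents of acid at low temperature and the cation is trapped by Et3SiH, conditions under which the aryl methoxymethyl ether and the C2–O1 bond should remain intact.

Step 8
Reactants: 13 2-methylbut-3-en-2-ol
Product: 15 methyl 2-methylbut-3-en-2-yl carbonate, via lithium alkoxide 14 (not isolated)
Conditions: n-BuLi, THF, −78 °C; ClCO2Me, −78 to 0 °C
Reagents that add atoms: methyl chloroformate, COC(=O)Cl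
Why: Deprotonation of the tertiary alcohol and O-acylation of the alkoxide with methyl chloroformate gives the allylic carbonate needed for the allylation of step 9.

Step 9
Reactants: 12 (2S)-3'-hydroxy-4'-(methoxymethoxy)-7-(triisopropylsilyloxy)flavan; 15 methyl 2-methylbut-3-en-2-yl carbonate
Product: 16 (2S)-4'-(methoxymethoxy)-3'-(2-methylbut-3-en-2-yloxy)-7-(triisopropylsilyloxy)flavan
Conditions: Pd(PPh3)4 (5 mol %), THF, 0 °C
Reagents that add atoms: none
Why: Tsuji–Trost O-allylation: zerovalent palladium ionises the carbonate with loss of CO2, the released methoxide deprotonates the only free phenol (3'-OH), and under kinetic control at 0 °C the phenoxide attacks the more substituted terminus of the 1,1-dimethylallyl palladium complex to give the tertiary ether.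

Step 10
Reactants: 16 (2S)-4'-(methoxymethoxy)-3'-(2-methylbut-3-en-2-yloxy)-7-(triisopropylsilyloxy)flavan
Product: 17 (2S)-3'-hydroxy-4'-(methoxymethoxy)-2'-(3-methylbut-2-enyl)-7-(triisopropylsilyloxy)flavan
Conditions: PhNEt2, 120 °C
Reagents that add atoms: none
Why: Aromatic Claisen rearrangement: the [3,3] shift of the 1,1-dimethylallyl ether, accelerated by the geminal methyl groups, delivers the CH2 terminus to C2', the only free ortho position of O3' since C4' carries the acetal oxygen, and tautomerisation gives the 2'-prenyl phenol without touching C2.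

Step 11
Reactants: 17 (2S)-3'-hydroxy-4'-(methoxymethoxy)-2'-(3-methylbut-2-enyl)-7-(triisopropylsilyloxy)flavan
Product: 18 (2S)-3'-(allyloxy)-4'-(methoxymethoxy)-2'-(3-methylbut-2-enyl)-7-(triisopropylsilyloxy)flavan
Conditions: allyl bromide, K2CO3, acetone, 56 °C
Reagents that add atoms: allyl bromide, C=CCBr
Why: Williamson etherification of the hindered 3'-phenol in acetone, a medium in which the aryl silyl ether is not cleaved, installs a non-migrating group that is removed only in the last step.

Step 12
Reactants: 18 (2S)-3'-(allyloxy)-4'-(methoxymethoxy)-2'-(3-methylbut-2-enyl)-7-(triisopropylsilyloxy)flavan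
Product: 19 (2S)-3'-(allyloxy)-4'-hydroxy-2'-(3-methylbut-2-enyl)-7-(triisopropylsilyloxy)flavan
Conditions: HCl (0.5 M), MeOH, 40 °C
Reagents that add atoms: none
Why: Acid-catalysed acetal exchange with methanol removes the methoxymethyl group and frees the 4'-phenol, while the aryl silyl ether, the allyl ether and the prenyl group (which has no free ortho hydroxyl to cyclise onto) should be unaffected.

Step 13
Reactants: 19 (2S)-3'-(allyloxy)-4'-hydroxy-2'-(3-methylbut-2-enyl)-7-(triisopropylsilyloxy)flavan
Product: 20 (2S)-3'-(allyloxy)-5'-formyl-4'-hydroxy-2'-(3-methylbut-2-enyl)-7-(triisopropylsilyloxy)flavan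
Conditions: MgCl2, Et3N, (CH2O)n, MeCN, 80 °C
Reagents that add atoms: paraformaldehyde (reacts as formaldehyde), C=O
Why: Magnesium-mediated ortho-formylation (Casnati–Skattebøl reaction): the magnesium phenoxide of the only free phenol binds formaldehyde and directs C–C bond formation to C5', its single unsubstituted ortho position, and the benzylic alkoxide is oxidised to the aldehyde by a second formaldehyde.

Step 14
Reactants: 20 (2S)-3'-(allyloxy)-5'-formyl-4'-hydroxy-2'-(3-methylbut-2-enyl)-7-(triisopropylsilyloxy)flavan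
Product: 21 (2S)-3'-(allyloxy)-5'-formyl-2'-(3-methylbut-2-enyl)-4',7-bis(triisopropylsilyloxy)flavan
Conditions: i-Pr3SiOTf, 2,6-lutidine, CH2Cl2, 0 °C
Reagents that add atoms: triisopropylsilyl trifluoromethanesulfonate, CC(C)[Si](OS(=O)(=O)C(F)(F)F)(C(C)C)C(C)C
Why: Silylation of the chelated phenol with the silyl triflate masks the acidic 4'-OH for the Grignard and titanium steps with a bulky group that should resist migration to the neighbouring alkoxide.

Step 15
Reactants: 21 (2S)-3'-(allyloxy)-5'-formyl-2'-(3-methylbut-2-enyl)-4',7-bis(triisopropylsilyloxy)flavan; 22 2-methylprop-1-enylmagnesium bromide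
Product: 23 (2S)-3'-(allyloxy)-5'-(1-hydroxy-3-methylbut-2-enyl)-2'-(3-methylbut-2-enyl)-4',7-bis(triisopropylsilyloxy)flavan as the mixture of C4'' epimers
Conditions: 22 (1.5 equiv, THF), THF, −78 °C; aq. NH4Cl at −78 °C
Reagents that add atoms: none
Why: Grignard 1,2-addition to the aldehyde creates C4'' with its allylic hydroxyl and the C2''=C3'' alkene; the remote C2 centre is not expected to bias the new carbinol, so both C4'' epimers should form, and the cold quench avoids silyl migration from the phenol oxygen to the alkoxide.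

Step 16
Reactants: 23 (2S)-3'-(allyloxy)-5'-(1-hydroxy-3-methylbut-2-enyl)-2'-(3-methylbut-2-enyl)-4',7-bis(triisopropylsilyloxy)flavan as the mixture of C4'' epimers
Product: 24 (2S)-3'-(allyloxy)-5'-{(R)-[(2R)-3,3-dimethyloxiran-2-yl](hydroxy)methyl}-2'-(3-methylbut-2-enyl)-4',7-bis(triisopropylsilyloxy)flavan
Conditions: Ti(OiPr)4 (0.2 equiv), D-(−)-diisopropyl tartrate (0.25 equiv), t-BuOOH (0.55 equiv), 4 Å molecular sieves, CH2Cl2, −20 °C
Reagents that add atoms: tert-butyl hydroperoxide, CC(C)(C)OO
Why: Sharpless epoxidation used as a resolution of the two C4'' epimers: the allylic alkoxide binds the Ti(OiPr)4–tartrate catalyst so that only the C2''=C3'' alkene (and neither the C2' prenyl group nor the allyl ether) is oxidised, D-(−)-tartrate delivers oxygen to the face that makes C3'' R, and only the 4''S alcohol reacts at a useful rate, giving the erythro (3''R,4''R) epoxy alcohol (the C4'' descriptor changes only because the CIP priorities change), while the 4''R epimer of 23 should remain and can be recycled by oxidation to the enone and reduction.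

Step 17
Reactants: 24 (2S)-3'-(allyloxy)-5'-{(R)-[(2R)-3,3-dimethyloxiran-2-yl](hydroxy)methyl}-2'-(3-methylbut-2-enyl)-4',7-bis(triisopropylsilyloxy)flavan
Product: 25 (2S)-3'-(allyloxy)-5'-{(R)-[(2R)-3,3-dimethyloxiran-2-yl](hydroxy)methyl}-2'-(3-methylbut-2-enyl)flavan-4',7-diol
Conditions: Bu4NF (2.5 equiv), AcOH (2.5 equiv), THF, 0 °C
Reagents that add atoms: none
Why: Fluoride cleavage of both aryl silyl ethers, buffered with acetic acid so that no phenoxide is present to open the epoxide at C3'' in a base-type 5-exo closure or to trigger epoxide migration, should release the free 4'-phenol of the key-step precursor.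

Step 18
Reactants: 25 (2S)-3'-(allyloxy)-5'-{(R)-[(2R)-3,3-dimethyloxiran-2-yl](hydroxy)methyl}-2'-(3-methylbut-2-enyl)flavan-4',7-diol
Product: 26 (3R,4R)-8-(allyloxy)-6-[(2S)-7-hydroxychroman-2-yl]-2,2-dimethyl-7-(3-methylbut-2-enyl)chroman-3,4-diol
Conditions: pyridinium p-toluenesulfonate (0.2 equiv), CH2Cl2, 0 to 23 °C
Reagents that add atoms: none
Why: The weak acid hydrogen-bonds to and partly protonates the epoxide oxygen, which lengthens the C2''–O bond because the tertiary carbon carries positive charge best, and the 4'-OH oxygen attacks C2'' from the side opposite to the leaving oxygen, forming the O4'–C2'' bond and releasing the C3'' hydroxyl. The closest known reaction is the acid-promoted cyclisation of ortho-(2,3-epoxy-3-methylbutyl)phenols to 3-hydroxy-2,2-dimethylchromans. Ring D is closed in a 6-endo-tet epoxide opening. No stereocentre is created: C2'' bears two methyl groups, C3'' keeps its C–O bond and C4'' is not involved, so the erythro (3''R,4''R) relationship set in step 16 appears as the cis diol. The step needs 6-endo over 5-exo selectivity, which the tertiary against secondary nature of the two epoxide carbons under acid catalysis and the electron-withdrawing C4'' hydroxyl next to C3'' should secure. It also needs the benzylic C4''–OH to stay un-ionised, which is why an acid as weak as pyridinium p-toluenesulfonate is used in a non-nucleophilic solvent, and the free 7-OH and the 3'-O-allyl group are simply carried along.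

Step 19
Reactants: 26 (3R,4R)-8-(allyloxy)-6-[(2S)-7-hydroxychroman-2-yl]-2,2-dimethyl-7-(3-methylbut-2-enyl)chroman-3,4-diol
Product: 27 (3R,4R)-6-[(2S)-7-hydroxychroman-2-yl]-2,2-dimethyl-7-(3-methylbut-2-enyl)chroman-3,4,8-triol
Conditions: Pd(PPh3)4 (5 mol %), morpholine, THF, 23 °C
Reagents that add atoms: none
Why: Zerovalent palladium ionises the aryl allyl ether to a π-allyl complex (Tsuji–Trost deallylation) that is captured by morpholine, which frees the 3'-phenol under neutral conditions that leave the prenyl group, the cis diol and the three stereocentres untouched.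

**Compound list**

1 | 7-hydroxychromone | O=c1ccoc2cc(O)ccc12 | starting material
2 | 7-(triisopropylsilyloxy)chromone | O=c1ccoc2cc(O[Si](C(C)C)(C(C)C)C(C)C)ccc12 | intermediate
3 | 5-bromo-2-hydroxybenzaldehyde | O=Cc1cc(Br)ccc1O | starting material
4 | 5-bromo-2-(methoxymethoxy)benzaldehyde | O=Cc1cc(Br)ccc1OCOC | intermediate
5 | 5-bromo-2-(methoxymethoxy)phenyl formate | O=COc1cc(Br)ccc1OCOC | intermediate
6 | 5-bromo-2-(methoxymethoxy)phenol | Oc1cc(Br)ccc1OCOC | intermediate
7 | lithium 5-lithio-2-(methoxymethoxy)phenolate | [Li]Oc1cc([Li])ccc1OCOC | intermediate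
8 | lithium [3-(lithiooxy)-4-(methoxymethoxy)phenyl]triisopropoxyborate | [Li+].CC(C)O[B-](OC(C)C)(OC(C)C)c1ccc(OCOC)c(O[Li])c1 | intermediate
9 | [3-hydroxy-4-(methoxymethoxy)phenyl]boronic acid | OB(O)c1ccc(OCOC)c(O)c1 | intermediate
10 | (2S)-3'-hydroxy-4'-(methoxymethoxy)-7-(triisopropylsilyloxy)flavanone | O=C1C[C@@H](c2ccc(OCOC)c(O)c2)Oc2cc(O[Si](C(C)C)(C(C)C)C(C)C)ccc21 | intermediate
11 | (2S)-3'-hydroxy-4'-(methoxymethoxy)-7-(triisopropylsilyloxy)flavan-4-ol, C4 epimers, 2,4-cis (4S) expected to predominate | OC1C[C@@H](c2ccc(OCOC)c(O)c2)Oc2cc(O[Si](C(C)C)(C(C)C)C(C)C)ccc21 | intermediate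
12 | (2S)-3'-hydroxy-4'-(methoxymethoxy)-7-(triisopropylsilyloxy)flavan | C1C[C@@H](c2ccc(OCOC)c(O)c2)Oc2cc(O[Si](C(C)C)(C(C)C)C(C)C)ccc21 | intermediate
13 | 2-methylbut-3-en-2-ol | C=CC(C)(C)O | starting material
14 | lithium 2-methylbut-3-en-2-olate | C=CC(C)(C)O[Li] | intermediate
15 | methyl 2-methylbut-3-en-2-yl carbonate | C=CC(C)(C)OC(=O)OC | intermediate
16 | (2S)-4'-(methoxymethoxy)-3'-(2-methylbut-3-en-2-yloxy)-7-(triisopropylsilyloxy)flavan | C1C[C@@H](c2ccc(OCOC)c(OC(C)(C)C=C)c2)Oc2cc(O[Si](C(C)C)(C(C)C)C(C)C)ccc21 | intermediate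
17 | (2S)-3'-hydroxy-4'-(methoxymethoxy)-2'-(3-methylbut-2-enyl)-7-(triisopropylsilyloxy)flavan | C1C[C@@H](c2ccc(OCOC)c(O)c2CC=C(C)C)Oc2cc(O[Si](C(C)C)(C(C)C)C(C)C)ccc21 | intermediate
18 | (2S)-3'-(allyloxy)-4'-(methoxymethoxy)-2'-(3-methylbut-2-enyl)-7-(triisopropylsilyloxy)flavan | C1C[C@@H](c2ccc(OCOC)c(OCC=C)c2CC=C(C)C)Oc2cc(O[Si](C(C)C)(C(C)C)C(C)C)ccc21 | intermediate
19 | (2S)-3'-(allyloxy)-4'-hydroxy-2'-(3-methylbut-2-enyl)-7-(triisopropylsilyloxy)flavan | C1C[C@@H](c2ccc(O)c(OCC=C)c2CC=C(C)C)Oc2cc(O[Si](C(C)C)(C(C)C)C(C)C)ccc21 | intermediate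
20 | (2S)-3'-(allyloxy)-5'-formyl-4'-hydroxy-2'-(3-methylbut-2-enyl)-7-(triisopropylsilyloxy)flavan | C1C[C@@H](c2cc(C=O)c(O)c(OCC=C)c2CC=C(C)C)Oc2cc(O[Si](C(C)C)(C(C)C)C(C)C)ccc21 | intermediate
21 | (2S)-3'-(allyloxy)-5'-formyl-2'-(3-methylbut-2-enyl)-4',7-bis(triisopropylsilyloxy)flavan | C1C[C@@H](c2cc(C=O)c(O[Si](C(C)C)(C(C)C)C(C)C)c(OCC=C)c2CC=C(C)C)Oc2cc(O[Si](C(C)C)(C(C)C)C(C)C)ccc21 | intermediate
22 | 2-methylprop-1-enylmagnesium bromide | CC(C)=C[Mg]Br | starting material
23 | (2S)-3'-(allyloxy)-5'-(1-hydroxy-3-methylbut-2-enyl)-2'-(3-methylbut-2-enyl)-4',7-bis(triisopropylsilyloxy)flavan, mixture of C4'' epimers | C1C[C@@H](c2cc(C(O)C=C(C)C)c(O[Si](C(C)C)(C(C)C)C(C)C)c(OCC=C)c2CC=C(C)C)Oc2cc(O[Si](C(C)C)(C(C)C)C(C)C)ccc21 | intermediate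
24 | (2S)-3'-(allyloxy)-5'-{(R)-[(2R)-3,3-dimethyloxiran-2-yl](hydroxy)methyl}-2'-(3-methylbut-2-enyl)-4',7-bis(triisopropylsilyloxy)flavan (erythro, 3''R,4''R) | C1C[C@@H](c2cc([C@@H](O)[C@H]3OC3(C)C)c(O[Si](C(C)C)(C(C)C)C(C)C)c(OCC=C)c2CC=C(C)C)Oc2cc(O[Si](C(C)C)(C(C)C)C(C)C)ccc21 | intermediate
25 | (2S)-3'-(allyloxy)-5'-{(R)-[(2R)-3,3-dimethyloxiran-2-yl](hydroxy)methyl}-2'-(3-methylbut-2-enyl)flavan-4',7-diol (key-step precursor) | C1C[C@@H](c2cc([C@@H](O)[C@H]3OC3(C)C)c(O)c(OCC=C)c2CC=C(C)C)Oc2cc(O)ccc21 | intermediate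
26 | (3R,4R)-8-(allyloxy)-6-[(2S)-7-hydroxychroman-2-yl]-2,2-dimethyl-7-(3-methylbut-2-enyl)chroman-3,4-diol (3'-O-allyl ether of the target) | CC(C)=CCc1c([C@@H]2CCc3ccc(O)cc3O2)cc2c(c1OCC=C)OC(C)(C)[C@H](O)[C@@H]2O | intermediate
27 | (3R,4R)-6-[(2S)-7-hydroxychroman-2-yl]-2,2-dimethyl-7-(3-methylbut-2-enyl)chroman-3,4,8-triol (CNP0228510.2) | CC(C)=CCc1c([C@@H]2CCc3ccc(O)cc3O2)cc2c(c1O)OC(C)(C)[C@H](O)[C@@H]2O | target

Total steps: 19
Longest linear sequence: 17 steps (steps 2 to 7 and 9 to 19, from 3)

**Steps most likely to fail**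

Step 16. The Ti(OiPr)4–tartrate catalyst may discriminate poorly between the two C4'' epimers, or react only sluggishly, because the methyl group cis to the carbinol on C2'' and the hindered ortho-silyloxyaryl group both slow this class of allylic alcohol. The epoxide would then be formed from both epimers or not at a useful rate. The fallback sets C4'' before the epoxidation instead of resolving it. It sets out from aldehyde 21: the alkenylzinc reagent made from 22 and ZnCl2 (magnesium halides sequestered with N,N,N',N'-tetraethylethylenediamine) is added in toluene at 0 °C in the presence of (2S)-3-exo-morpholinoisoborneol (10 mol %). Amino-alcohol-catalysed alkenylzinc additions to aryl aldehydes follow the facial sense of the dialkylzinc additions, which give S carbinols with this ligand, so this should give the single 4''S allylic alcohol F1. Epoxidation of F1 under the conditions of step 16 with a full equivalent of t-BuOOH, now a matched reagent-controlled reaction and no longer a resolution, rejoins the route at 24.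

Step 18. Ionisation of the benzylic C4''–O bond of the ortho-hydroxybenzyl alcohol (ortho-quinone methide formation, loss of the C4'' configuration) or attack of the phenol at C3'' (5-exo closure) may compete with the 6-endo opening. The fallback removes the ionisable hydroxyl before the ring is closed and restores it afterwards. It sets out from 24: Dess–Martin oxidation (CH2Cl2, NaHCO3, 0 °C) gives the aryl epoxy ketone F2; Bu4NF/AcOH in THF at 0 °C gives the ortho-hydroxyaryl epoxy ketone F3; pyridinium p-toluenesulfonate in CH2Cl2 then closes ring D by attack of the 4'-OH at the tertiary β-carbon, the α-carbon of an epoxy ketone being deactivated toward cationic opening, to give the 3''-hydroxy-2'',2''-dimethylchroman-4''-one F4 with C3'' untouched. NaBH4 in MeOH at −40 °C should deliver hydride to the carbonyl face away from the pseudo-axial C2'' methyl group and the C3'' hydroxyl, which places the new C4'' hydroxyl cis to the C3'' hydroxyl and rejoins the route at 26.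

Step 5. Poor facial selectivity, or slow addition to the electron-rich 7-silyloxychromone with competing protodeboronation, would leave C2 poorly defined. The fallback separates the C–C bond formation from the setting of C2. It sets out from 2 and 9: the same coupling run with Pd(OCOCF3)2 and achiral 2,2'-bipyridine gives the racemic flavanone F5. Asymmetric transfer hydrogenation with RuCl[(S,S)-TsDPEN](p-cymene) in HCO2H–Et3N at 23 °C then acts as a kinetic resolution: this catalyst gives 4S benzylic alcohols from chromanones, and only in the 2S enantiomer is that the intrinsically preferred face leading to the 2,4-cis alcohol, so the 2S enantiomer should be reduced to the (2S,4S) alcohol, which is 11, where the route is rejoined. The unreacted (2R)-flavanone F6 is separated and can be racemised with base through ring opening and re-closure and recycled.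

Further compounds
F1 | step 16 | (2S)-3'-(allyloxy)-5'-[(1S)-1-hydroxy-3-methylbut-2-enyl]-2'-(3-methylbut-2-enyl)-4',7-bis(triisopropylsilyloxy)flavan | C1C[C@@H](c2cc([C@@H](O)C=C(C)C)c(O[Si](C(C)C)(C(C)C)C(C)C)c(OCC=C)c2CC=C(C)C)Oc2cc(O[Si](C(C)C)(C(C)C)C(C)C)ccc21
F2 | step 18 | (2S)-3'-(allyloxy)-5'-[(2S)-3,3-dimethyloxirane-2-carbonyl]-2'-(3-methylbut-2-enyl)-4',7-bis(triisopropylsilyloxy)flavan | C1C[C@@H](c2cc(C(=O)[C@H]3OC3(C)C)c(O[Si](C(C)C)(C(C)C)C(C)C)c(OCC=C)c2CC=C(C)C)Oc2cc(O[Si](C(C)C)(C(C)C)C(C)C)ccc21
F3 | step 18 | (2S)-3'-(allyloxy)-5'-[(2S)-3,3-dimethyloxirane-2-carbonyl]-2'-(3-methylbut-2-enyl)flavan-4',7-diol | C1C[C@@H](c2cc(C(=O)[C@H]3OC3(C)C)c(O)c(OCC=C)c2CC=C(C)C)Oc2cc(O)ccc21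
F4 | step 18 | (3S)-8-(allyloxy)-3-hydroxy-6-[(2S)-7-hydroxychroman-2-yl]-2,2-dimethyl-7-(3-methylbut-2-enyl)chroman-4-one | CC(C)=CCc1c([C@@H]2CCc3ccc(O)cc3O2)cc2c(c1OCC=C)OC(C)(C)[C@H](O)C2=O
F5 | step 5 | racemic 3'-hydroxy-4'-(methoxymethoxy)-7-(triisopropylsilyloxy)flavanone | O=C1CC(c2ccc(OCOC)c(O)c2)Oc2cc(O[Si](C(C)C)(C(C)C)C(C)C)ccc21
F6 | step 5 | (2R)-3'-hydroxy-4'-(methoxymethoxy)-7-(triisopropylsilyloxy)flavanone | O=C1C[C@H](c2ccc(OCOC)c(O)c2)Oc2cc(O[Si](C(C)C)(C(C)C)C(C)C)ccc21
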